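- Late in the green run, at 20.0 min and 40.0 min, E reads 0% while J and L together read 97.7% and 103% of the charge.

common to all: D 0.71 mM (held)
- green: E 15 mM (fed, over 1.0 min); run made earlier
- flask: E 10 mM (fed, over 1.0 min); time 2.0 h

green run (percent of the E charged)

| time / min | E / % | J / % | L / % |
|---|---|---|---|
| 3.00 | 8.1 | 20.9 | 6.8 |
| 5.00 | 1.0 | 31.0 | 9.5 |
| 10.0 | 1.1 | 62.6 | 22.6 |
| 20.0 | 0 | 70.4 | 27.3 |
| 40.0 | 0 | 72.4 | 30.4 |

(each reading ± 1 percentage point)

- at 2.0 h, what has stopped the reaction, if anything has (it is still moving / forward and back rates have come level / all of E has reacted)
- share of the E used up at 2.0 h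
- J at 2.0 h, in percent of the E charged
- L at 2.0 h, in percent of the E charged

- the analysis behind the earlier runs scatters by 1 percentage point, standard deviation
- at the start none of D is in solution
- the reaction counts as stopped when no species that holds the E changes by six tenths of a point or more over the second half of the time

- The first estimate concerns E: green reads 0% at 20.0 min, and the flask is given 2.0 h, longer by a factor of 6.00, so E in the flask is expected to be gone by the asked time.
- The second estimate takes the balance from there: at 5.00 min green accounts for 41.5% of its charge, so unseen forms hold the rest, but the late sums lie within a few scatters of the whole, so J and L in the flask are expected to share the whole charge.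
- Dividing the rise of L by the rise of J removes time and, with the sum fixed, leaves one number: the end split, the fraction of J plus L that is L (an overall selectivity), pooled over the last two green readings, 28.8%.
- Carried to the flask, this reckoning of mine gives L 28.8% and J 71.2%.
- The weak link is the quotient of rates itself: from 20.0 min to 40.0 min green gains 3.1 percentage points of L and 2 points of J, each a difference of readings scattering by 1 point, so that quotient cannot be read.
- The quotient of amounts replaces it: read singly, the green split is 27.9% and then 29.6%, readings with their scatter, and this reckoning expects L in the flask near them, provided the split carries from 15 mM to 10 mM; green shows one charge and cannot test that.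
- The forecast says all of E has reacted, with conversion 100%, J 68% (62% to 73%) and L 32% (27% to 38%); it differs from my reckoning by lowering J, on the ground that “selectivity appears to favour J at high loading”.

    J ⇌ L (K = 0.390, k = 0.00710 s⁻¹)
    D ⇌ Q, rate k2*(csat - [Q]) (kL = 6.90 s⁻¹)
    G + X → J (k = 81.0 L mol⁻¹ s⁻¹)
    E → G (k = 0.0170 s⁻¹)
    Q → X (k = 0.0300 s⁻¹)

- In the flask at 2.0 h, all of E has reacted: conversion is 100%, J 71.9% and L 28.1%, a split of 28.1%. The relaxation half-life of J and L by their own step, both ways together, is 0.457 min, short against 2.0 h, and the flask reads J 71.9% at 0.400 h. The green split 28.8%, carried to the neighbour flask with 25 mM of E, puts J at 71.2% of that charge, and at 2.00 h that neighbour flask holds J at 71.9%.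

Readings and results stem from a simulated flask on assumed constants, noise included.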